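**Strategy.** The cyclohexane ring (C1–C6, quinic acid numbering) is cut across C2–C3 and C6–C1 into buta-1,3-diene (C3–C6) and a two-carbon 2-oxyacrylate unit (C2=C1) carrying O-1 and the carboxyl carbon C7. The feature exploited is the tertiary α-hydroxy acid at C1: O-1 and C7 are tied into a temporary 1,3-dioxolan-4-one ring (a chiral 5-methylidene dienophile from (R)-lactic acid) whose acetal tert-butyl group shields one face. One Diels–Alder reaction then closes the carbocycle and sets quaternary C1. The carboxyl, cis to O-5, relays this chirality to C5, C4 and C3 through a bridging γ-lactone before the 4,5-diol is esterified with protected vanilloyl groups.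

Key step: step 3

Remark: locants follow quinic acid numbering (C1 = quaternary carbinol carbon bearing carboxyl C7; C2, C6 = methylenes; O-3 free; O-4 and O-5 vanilloylated), so the target is treated as 4,5-di-O-vanilloyl-(−)-quinic acid, which is what its stereodescriptors encode.

Step 1
Reactants: 1 (R)-lactic acid; 2 pivalaldehyde
Product: 3 (2R,5R)-2-tert-butyl-5-methyl-1,3-dioxolan-4-one
Conditions: p-TsOH (cat.), H2SO4 (cat.), pentane, reflux with azeotropic water removal; crystallisation from pentane at −78 °C
Reagents that add atoms: none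
Why: Acid-catalysed acetalisation of the α-hydroxy acid, in which the lactate stereocentre sets the new acetal centre because the 2,5-cis dioxolanone is the favoured isomer and the minor trans isomer is removed by low-temperature crystallisation.

Step 2
Reactants: 3 (2R,5R)-2-tert-butyl-5-methyl-1,3-dioxolan-4-one
Product: 5 (2R)-2-tert-butyl-5-methylidene-1,3-dioxolan-4-one, via bromo acetal 4 (not isolated)
Conditions: NBS, AIBN (cat.), cyclohexane, reflux; then Et3N, 0 °C to rt
Reagents that add atoms: none
Why: Wohl–Ziegler radical bromination at the captodative C-5 hydrogen followed by E2 dehydrobromination gives the exocyclic alkene; the lactate stereocentre is erased, but its chirality already resides in the untouched acetal carbon.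

Step 3
Reactants: 5 (2R)-2-tert-butyl-5-methylidene-1,3-dioxolan-4-one; 6 buta-1,3-diene
Product: 7 (2R,5S)-2-tert-butyl-1,3-dioxaspiro[4.5]dec-7-en-4-one
Conditions: 6 (excess), BHT (cat.), toluene, sealed vessel, 100 °C
Reagents that add atoms: none
Why: A concerted, suprafacial thermal [4+2] cycloaddition of normal electron demand joins s-cis butadiene (C3=C4–C5=C6) to the captodative exocyclic alkene C2=C1 of 5, whose LUMO is lowered by the lactone carbonyl. The closest known reaction type is the Diels–Alder reaction of 5-methylidene-1,3-dioxolan-4-ones, used as chiral α-hydroxyacrylate equivalents, with simple dienes. The cyclohexene ring closes in the [4+2] mode with spiro fusion at C1, forming C2–C3 and C6–C1 together and leaving the C4=C5 alkene as the handle for later oxygenation. The only new stereocentre, quaternary C1, is controlled by the acetal carbon: the tert-butyl group blocks one face of the flat dioxolanone, so the diene should add anti to it and C6 ends up trans to tert-butyl. Because butadiene is symmetric and unsubstituted, no regiochemical or endo/exo question arises and π-facial selectivity is the single selectivity required; BHT and moderate temperature are meant to hold back radical polymerisation of 5.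

Step 4
Reactants: 7 (2R,5S)-2-tert-butyl-1,3-dioxaspiro[4.5]dec-7-en-4-one
Product: 9 (1S,4R,5R)-1-hydroxy-4-iodo-6-oxabicyclo[3.2.1]octan-7-one, via lithium carboxylate 8 (not isolated)
Conditions: LiOH·H2O, THF–H2O, 0 °C to rt; then NaHCO3, KI, I2, 0 °C to rt, dark; Na2S2O3 work-up
Reagents that add atoms: lithium hydroxide, [Li+].[OH-]; iodine, II
Why: Hydroxide cleaves the acetal-ester with release of pivalaldehyde, and the carboxylate then undergoes kinetic iodolactonisation onto the nearer alkene carbon C5 to give the γ-lactone, the tether forcing O-5 cis to the carboxyl on C1 and anti addition placing iodine trans at C4.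

Step 5
Reactants: 9 (1S,4R,5R)-1-hydroxy-4-iodo-6-oxabicyclo[3.2.1]octan-7-one
Product: 10 (1S,5R)-1-hydroxy-6-oxabicyclo[3.2.1]oct-3-en-7-one
Conditions: DBU, toluene, 80 °C
Reagents that add atoms: none
Why: E2 dehydroiodination in which the axial iodide at C4 has an anti-periplanar hydrogen only at C3 (the C5 hydrogen is equatorial), so the alkene should form between C3 and C4.

Step 6
Reactants: 10 (1S,5R)-1-hydroxy-6-oxabicyclo[3.2.1]oct-3-en-7-one
Product: 11 (1S,3R,4R,5R)-1,3,4-trihydroxy-6-oxabicyclo[3.2.1]octan-7-one (quinide)
Conditions: OsO4 (cat.), NMO, acetone–H2O, rt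
Reagents that add atoms: N-methylmorpholine N-oxide, C[N+]1([O-])CCOCC1; water, O; osmium tetroxide (catalytic oxygen carrier), O=[Os](=O)(=O)=O
Why: Catalytic OsO4 syn-dihydroxylation from the convex face of the bicycle, anti to the lactone bridge, sets O-3 and O-4 cis to each other and trans to O-5, as in quinic acid.

Step 7
Reactants: 11 quinide
Product: 12 (1S,3R,4R,5R)-3-(benzyloxy)-1,4-dihydroxy-6-oxabicyclo[3.2.1]octan-7-one (3-O-benzylquinide)
Conditions: Bu2SnCl2 (cat.), BnBr, K2CO3, Bu4NBr (cat.), MeCN, 60 °C
Reagents that add atoms: benzyl bromide, BrCc1ccccc1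
Why: Tin-acetal mediated regioselective O-alkylation, in which the cis-3,4-diol forms a cyclic dibutylstannylene whose equatorial oxygen O-3 is the more nucleophilic, while the axial 4-OH beside the lactone bridge and the tertiary 1-OH stay free; no stereocentre changes.

Step 8
Reactants: 12 3-O-benzylquinide
Product: 14 benzyl 3-O-benzylquinate, via caesium carboxylate 13 (not isolated)
Conditions: CsOH·H2O, THF–H2O, 0 °C; evaporate; BnBr, DMF, rt
Reagents that add atoms: caesium hydroxide, [Cs+].[OH-]; benzyl bromide, BrCc1ccccc1
Why: Saponification of the strained γ-lactone followed by SN2 O-alkylation of the caesium carboxylate frees O-5 and masks the acid, the ring flipping to the quinate chair with O-4 and O-5 trans-diequatorial and no stereocentre touched.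

Step 9
Reactants: 14 benzyl 3-O-benzylquinate; 15 4-(benzyloxy)-3-methoxybenzoic acid (first of the two equivalents consumed)
Product: 17 benzyl 3-O-benzyl-4,5-bis-O-[4-(benzyloxy)-3-methoxybenzoyl]quinate, via acid chloride 16 (not isolated)
Conditions: 15 (2.3 equiv), (COCl)2, DMF (cat.), CH2Cl2, 0 °C to rt, evaporate; then 14 (1 equiv), pyridine, DMAP (cat.), CH2Cl2, 0 °C to rt
Reagents that add atoms: 4-(benzyloxy)-3-methoxybenzoic acid (second equivalent of 15, likewise converted into 16), COc1cc(C(=O)O)ccc1OCc1ccccc1
Why: DMAP-catalysed acylation (nucleophilic acyl substitution) by two equivalents of the acid chloride made in situ should esterify both equatorial secondary hydroxyls, one acyl group going to O-4 and one to O-5, the axial tertiary 1-OH being too hindered and O-3 blocked, and since both acyl groups are the same a 4/5 acyl shift would not matter.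

Step 10
Reactants: 17 benzyl 3-O-benzyl-4,5-bis-O-[4-(benzyloxy)-3-methoxybenzoyl]quinate
Product: 18 burkinabin C
Conditions: H2 (1 atm), Pd(OH)2/C, EtOAc–EtOH, rt
Reagents that add atoms: none
Why: Heterogeneous catalytic hydrogenolysis cleaves the benzyl ester, both aryl benzyl ethers and the O-3 benzyl ether under neutral conditions that keep the aryl esters and avoid base-induced acyl migration to the freed 3-OH.

**Compound list**

1 | (R)-lactic acid, (2R)-2-hydroxypropanoic acid | C[C@@H](O)C(=O)O | starting material
2 | pivalaldehyde, 2,2-dimethylpropanal | CC(C)(C)C=O | starting material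
3 | (2R,5R)-2-tert-butyl-5-methyl-1,3-dioxolan-4-one (methyl and tert-butyl cis) | C[C@H]1O[C@@H](C(C)(C)C)OC1=O | intermediate
4 | (2S,5S)-5-bromo-2-tert-butyl-5-methyl-1,3-dioxolan-4-one (Br trans to tert-butyl; acetal carbon unchanged in space, descriptor changed only by the bromine priority) | C[C@@]1(Br)O[C@@H](C(C)(C)C)OC1=O | intermediate
5 | (2R)-2-tert-butyl-5-methylidene-1,3-dioxolan-4-one | C=C1O[C@@H](C(C)(C)C)OC1=O | intermediate
6 | buta-1,3-diene | C=CC=C | starting material
7 | (2R,5S)-2-tert-butyl-1,3-dioxaspiro[4.5]dec-7-en-4-one (allylic ring CH2 trans to tert-butyl) | C1C=CC[C@]2(C1)O[C@@H](C(C)(C)C)OC2=O | intermediate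
8 | lithium (1S)-1-hydroxycyclohex-3-ene-1-carboxylate | C1C=CC[C@](O)(C(=O)[O-])C1.[Li+] | intermediate
9 | (1S,4R,5R)-1-hydroxy-4-iodo-6-oxabicyclo[3.2.1]octan-7-one | I[C@@H]1CC[C@]2(O)C[C@H]1OC2=O | intermediate
10 | (1S,5R)-1-hydroxy-6-oxabicyclo[3.2.1]oct-3-en-7-one | C1=CC[C@]2(O)C[C@H]1OC2=O | intermediate
11 | quinide, (1S,3R,4R,5R)-1,3,4-trihydroxy-6-oxabicyclo[3.2.1]octan-7-one | O[C@@H]1[C@H](O)C[C@]2(O)C[C@H]1OC2=O | intermediate
12 | 3-O-benzylquinide, (1S,3R,4R,5R)-3-(benzyloxy)-1,4-dihydroxy-6-oxabicyclo[3.2.1]octan-7-one | O[C@@H]1[C@H](OCc3ccccc3)C[C@]2(O)C[C@H]1OC2=O | intermediate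
13 | caesium 3-O-benzylquinate (configuration of (−)-quinic acid) | O[C@@H]1[C@H](OCc2ccccc2)C[C@@](O)(C(=O)[O-])C[C@H]1O.[Cs+] | intermediate
14 | benzyl 3-O-benzylquinate (1-OH, 3-OBn and 4-OH cis; 5-OH trans to them and cis to the ester) | O[C@@H]1[C@H](OCc2ccccc2)C[C@@](O)(C(=O)OCc2ccccc2)C[C@H]1O | intermediate
15 | 4-(benzyloxy)-3-methoxybenzoic acid | COc1cc(C(=O)O)ccc1OCc1ccccc1 | starting material
16 | 4-(benzyloxy)-3-methoxybenzoyl chloride | COc1cc(C(Cl)=O)ccc1OCc1ccccc1 | intermediate
17 | benzyl 3-O-benzyl-4,5-bis-O-[4-(benzyloxy)-3-methoxybenzoyl]quinate | COc1cc(C(=O)O[C@@H]2[C@H](OCc3ccccc3)C[C@@](O)(C(=O)OCc3ccccc3)C[C@H]2OC(=O)c2ccc(OCc3ccccc3)c(OC)c2)ccc1OCc1ccccc1 | intermediate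
18 | burkinabin C, 4,5-di-O-vanilloyl-(−)-quinic acid | COc1cc(C(=O)O[C@@H]2[C@H](O)C[C@@](O)(C(=O)O)C[C@H]2OC(=O)c2ccc(O)c(OC)c2)ccc1O | target

**Step count.** Total: 10 steps. Longest linear sequence: 10 steps (1 to 18); 2, 6 and 15 enter as commercial materials, 15 in two equivalents.

**Steps most likely to fail**

Step 3 (key cycloaddition). At the temperature butadiene needs, radical polymerisation of the captodative dienophile may outrun cycloaddition, or facial selectivity may erode. The fallback replaces acetal control by a racemic cycloaddition and classical resolution. It sets out from 6 and commercial methyl 2-acetoxyacrylate: thermal Diels–Alder reaction (toluene, sealed vessel, BHT) should give racemic methyl 1-(acetyloxy)cyclohex-3-ene-1-carboxylate F1. LiOH in aqueous THF and acidification give racemic 1-hydroxycyclohex-3-ene-1-carboxylic acid F2. Crystallisation of a diastereomeric salt with enantiopure 1-phenylethylamine is intended to give 1-phenylethylammonium (S)-1-hydroxycyclohex-3-ene-1-carboxylate F3; the amine enantiomer that crystallises with the (S)-acid is chosen by trial. LiOH liberates the amine and gives 8, where the fallback rejoins the route at the iodolactonisation half of step 4.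

Step 7 (regioselective O-3 benzylation). Regioselectivity may be lost through alkylation at axial O-4 or tertiary O-1, or carbonate may open the lactone. The fallback changes the protecting group and its mode of introduction. It sets out from 11: kinetic silylation of the most accessible, equatorial hydroxyl (TBSCl, imidazole, DMF, 0 °C) should give 3-O-(tert-butyldimethylsilyl)quinide F4. CsOH then BnBr, as in step 8, gives benzyl 3-O-(tert-butyldimethylsilyl)quinate F5. Acylation with two equivalents of 16, as in step 9, gives benzyl 3-O-(tert-butyldimethylsilyl)-4,5-bis-O-[4-(benzyloxy)-3-methoxybenzoyl]quinate F6. HF·pyridine in THF removes the silyl ether under acidic, migration-free conditions to give benzyl 4,5-bis-O-[4-(benzyloxy)-3-methoxybenzoyl]quinate F7. Hydrogenolysis as in step 10 then gives 18, where the fallback rejoins the route.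

Step 9 (double acylation). The reaction may stall after the first ester because O-4 is flanked on both sides, and forcing it may acylate the tertiary 1-OH. The fallback spreads the two acylations across the lactone opening, one equivalent of acid chloride each time. It sets out from 12, where the axial 4-OH is the only free secondary hydroxyl: acylation with one equivalent of 16 (pyridine, DMAP, warming) should give 3-O-benzyl-4-O-[4-(benzyloxy)-3-methoxybenzoyl]quinide F8. One equivalent of CsOH at 0 °C should open the strained, α-hydroxy-activated lactone faster than it cleaves the electron-rich aryl ester; BnBr in DMF then gives benzyl 3-O-benzyl-4-O-[4-(benzyloxy)-3-methoxybenzoyl]quinate F9. A shift of the acyl group from O-4 to O-5 at this stage would be harmless, because the remaining hydroxyl receives the same acyl group. A second acylation with one equivalent of 16 gives 17, where the fallback rejoins the route.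

**Further compounds**

F1 | step 3 | methyl 1-(acetyloxy)cyclohex-3-ene-1-carboxylate (racemic) | COC(=O)C1(OC(C)=O)CCC=CC1
F2 | step 3 | 1-hydroxycyclohex-3-ene-1-carboxylic acid (racemic) | OC(=O)C1(O)CCC=CC1
F3 | step 3 | 1-phenylethylammonium (S)-1-hydroxycyclohex-3-ene-1-carboxylate (the enantiopure amine is drawn without its configuration) | C1C=CC[C@](O)(C(=O)[O-])C1.CC([NH3+])c1ccccc1
F4 | step 7 | 3-O-(tert-butyldimethylsilyl)quinide | O[C@@H]1[C@H](O[Si](C)(C)C(C)(C)C)C[C@]2(O)C[C@H]1OC2=O
F5 | step 7 | benzyl 3-O-(tert-butyldimethylsilyl)quinate | O[C@@H]1[C@H](O[Si](C)(C)C(C)(C)C)C[C@@](O)(C(=O)OCc2ccccc2)C[C@H]1O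
F6 | step 7 | benzyl 3-O-(tert-butyldimethylsilyl)-4,5-bis-O-[4-(benzyloxy)-3-methoxybenzoyl]quinate | COc1cc(C(=O)O[C@@H]2[C@H](O[Si](C)(C)C(C)(C)C)C[C@@](O)(C(=O)OCc3ccccc3)C[C@H]2OC(=O)c2ccc(OCc3ccccc3)c(OC)c2)ccc1OCc1ccccc1
F7 | step 7 | benzyl 4,5-bis-O-[4-(benzyloxy)-3-methoxybenzoyl]quinate | COc1cc(C(=O)O[C@@H]2[C@H](O)C[C@@](O)(C(=O)OCc3ccccc3)C[C@H]2OC(=O)c2ccc(OCc3ccccc3)c(OC)c2)ccc1OCc1ccccc1
F8 | step 9 | 3-O-benzyl-4-O-[4-(benzyloxy)-3-methoxybenzoyl]quinide | COc1cc(C(=O)O[C@@H]2[C@H](OCc3ccccc3)C[C@]4(O)C[C@H]2OC4=O)ccc1OCc1ccccc1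
F9 | step 9 | benzyl 3-O-benzyl-4-O-[4-(benzyloxy)-3-methoxybenzoyl]quinate | COc1cc(C(=O)O[C@@H]2[C@H](OCc3ccccc3)C[C@@](O)(C(=O)OCc3ccccc3)C[C@H]2O)ccc1OCc1ccccc1
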